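**Plan**
- Retrosynthesis: the three benzyl ethers (O5, O7, O5') and then the O3 methyl with its C3–O bond are removed, which leaves a 3-unsubstituted flavone.
- Ring C is then cut at C4a–C4, C4–C3 and O1–C2 into a ring A iodophenol triacetate, carbon monoxide and a ring B arylacetylene.
- This works because C4 is a lone carbonyl carbon between C4a and C3, and ring A has a single C–H (the future C4a) flanked by two equivalent oxygens. The iodide therefore has one possible site, and either oxygen can become O1.
- Forward: ring A (5 steps) and ring B (4 steps) are made separately and ring C is closed in the three-component annulation. C3 is then oxygenated by epoxidation and isomerisation, O3 is methylated and the benzyl groups are removed.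
- Stereochemistry: the target has no stereocentre. The only stereogenic intermediate is a racemic epoxide, which is flattened again when it opens.

Key step: step 10

Remark on the chemistry: enaminone 15 is drawn as its E isomer, although either geometry would close to the same flavone; epoxide 18 is racemic and one enantiomer is drawn.

**Route**

Step 1
Reactants: 1 1,3,5-tris(benzyloxy)benzene
Product: 2 1,3,5-tris(benzyloxy)-2,4-dibromobenzene
Conditions: NBS (2.05 equiv), CH2Cl2, −20 → 0 °C, dark
Reagents that add atoms: N-bromosuccinimide, O=C1CCC(=O)N1Br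
Why: Electrophilic aromatic bromination of a trialkoxybenzene, in which each bromine lowers the reactivity of the remaining position so that two equivalents of NBS at low temperature should stop at the dibromide.

Step 2
Reactants: 2 1,3,5-tris(benzyloxy)-2,4-dibromobenzene
Product: 3 1,3,5-tris(benzyloxy)-2,4-dimethoxybenzene
Conditions: NaOMe (25% in MeOH, excess), CuI (20 mol%), DMF, 110 °C
Reagents that add atoms: sodium methoxide, [Na+].[O-]C
Why: Copper-catalysed Ullmann-type methoxylation of aryl bromides is a standard way to turn bromo-polyalkoxybenzenes into methyl ethers, and benzyl ethers are inert to methoxide.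

Step 3
Reactants: 3 1,3,5-tris(benzyloxy)-2,4-dimethoxybenzene
Product: 4 2,4-dimethoxybenzene-1,3,5-triol
Conditions: H2 (1 atm), 10% Pd/C, EtOAc/MeOH, rt; product kept under argon and used directly
Reagents that add atoms: none
Why: Hydrogenolysis of benzyl aryl ethers over palladium on carbon should free the three phenols and leave the methyl ethers untouched.

Step 4
Reactants: 4 2,4-dimethoxybenzene-1,3,5-triol
Product: 5 2-iodo-4,6-dimethoxybenzene-1,3,5-triol
Conditions: NIS (1.0 equiv), MeCN, 0 °C, argon, dark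
Reagents that add atoms: N-iodosuccinimide, O=C1CCC(=O)N1I
Why: Electrophilic iodination of a phloroglucinol can only occur at the single free ring position, which is ortho to two hydroxyls and para to the third, and one equivalent of NIS in the cold should limit oxidation of the ring.

Step 5
Reactants: 5 2-iodo-4,6-dimethoxybenzene-1,3,5-triol
Product: 6 2-iodo-4,6-dimethoxybenzene-1,3,5-triyl triacetate
Conditions: Ac2O, pyridine, DMAP (cat.), CH2Cl2, 0 °C → rt
Reagents that add atoms: acetic anhydride, CC(=O)OC(C)=O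
Why: DMAP-catalysed O-acetylation should cap all three phenols, which makes the ring less electron-rich for oxidative addition and stores the phenol nucleophiles for the annulation.

Step 6
Reactants: 7 2,4-dimethoxyphenol
Product: 8 1-(benzyloxy)-2,4-dimethoxybenzene
Conditions: BnBr, K2CO3, acetone, reflux
Reagents that add atoms: benzyl bromide, BrCc1ccccc1
Why: Williamson ether synthesis on the phenoxide.

Step 7
Reactants: 8 1-(benzyloxy)-2,4-dimethoxybenzene
Product: 9 1-(benzyloxy)-5-iodo-2,4-dimethoxybenzene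
Conditions: NIS, CF3CO2H (cat.), MeCN, rt
Reagents that add atoms: N-iodosuccinimide, O=C1CCC(=O)N1I
Why: Acid-activated NIS iodination should go to C5, which is para to the 2-methoxy and ortho to the 4-methoxy group, whereas C3 is crowded between two methoxy groups and C6 is activated only by the benzyloxy group.

Step 8
Reactants: 9 1-(benzyloxy)-5-iodo-2,4-dimethoxybenzene; 10 ethynyltrimethylsilane
Product: 11 {[5-(benzyloxy)-2,4-dimethoxyphenyl]ethynyl}trimethylsilane
Conditions: PdCl2(PPh3)2 (2 mol%), CuI (4 mol%), Et3N, THF, 50 °C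
Reagents that add atoms: none
Why: Sonogashira coupling of an aryl iodide with a terminal alkyne, for which electron-rich aryl iodides are routine substrates.

Step 9
Reactants: 11 {[5-(benzyloxy)-2,4-dimethoxyphenyl]ethynyl}trimethylsilane
Product: 12 1-(benzyloxy)-5-ethynyl-2,4-dimethoxybenzene
Conditions: K2CO3 (cat.), MeOH/THF, rt
Reagents that add atoms: none
Why: Carbonate-catalysed methanolysis of the C(sp)–Si bond is the standard release of a terminal alkyne from its trimethylsilyl derivative.

Step 10
Reactants: 6 2-iodo-4,6-dimethoxybenzene-1,3,5-triyl triacetate; 12 1-(benzyloxy)-5-ethynyl-2,4-dimethoxybenzene; 13 carbon monoxide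
Product: 16 2-[5-(benzyloxy)-2,4-dimethoxyphenyl]-5,7-dihydroxy-6,8-dimethoxy-4H-chromen-4-one, via ynone triacetate 14 (not isolated), via enaminone triol 15 (not isolated)
Conditions: PdCl2(PPh3)2 (5 mol%), dppp (5 mol%), thiourea (5 mol%), CO (1 atm), Et2NH, 40 °C; dilute aq. HCl work-up
Reagents that add atoms: none
Why: Oxidative addition of the C–I bond of 6 to zerovalent palladium (generated from PdCl2(PPh3)2 under the conditions) is followed by migratory insertion of CO, and the acylpalladium complex is intercepted by alkyne 12 to release ynone 14, which sets C4a–C4 and C4–C3; Et2NH then strips the three acetyl groups by aminolysis and adds in conjugate fashion to give enaminone 15. A phenoxide ortho to the ketone attacks C2 of 15 and diethylamine is expelled (addition–elimination), which forms O1–C2 and closes ring C in a 6-endo-trig manner. The closest known reaction type is the palladium-catalysed carbonylative annulation of ortho-iodophenol acetates with terminal alkynes and CO to flavones. No stereocentre is created. The step needs 6-endo closure to the flavone instead of 5-exo closure to the aurone, which passage through the enaminone secures because its amine-bearing carbon C2 is the only electrophilic site left for the phenoxide, and it needs CO uptake to outrun direct alkynylation, which the CO atmosphere and the doubly ortho-substituted arylpalladium should favour. No choice between hydroxyls arises, because the two oxygens flanking the iodide in 6 are equivalent by symmetry and the one not used becomes the 5-hydroxyl.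

Step 11
Reactants: 16 2-[5-(benzyloxy)-2,4-dimethoxyphenyl]-5,7-dihydroxy-6,8-dimethoxy-4H-chromen-4-one
Product: 17 5,7-bis(benzyloxy)-2-[5-(benzyloxy)-2,4-dimethoxyphenyl]-6,8-dimethoxy-4H-chromen-4-one
Conditions: BnBr (3 equiv), K2CO3, DMF, 70 °C
Reagents that add atoms: benzyl bromide, BrCc1ccccc1
Why: Williamson etherification, in which the acidic 7-hydroxyl reacts first and the hydrogen-bonded 5-hydroxyl follows with excess benzyl bromide in warm DMF.

Step 12
Reactants: 17 5,7-bis(benzyloxy)-2-[5-(benzyloxy)-2,4-dimethoxyphenyl]-6,8-dimethoxy-4H-chromen-4-one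
Product: 19 5,7-bis(benzyloxy)-2-[5-(benzyloxy)-2,4-dimethoxyphenyl]-3-hydroxy-6,8-dimethoxy-4H-chromen-4-one, via flavone 2,3-epoxide 18 (not isolated)
Conditions: dimethyldioxirane (acetone solution), CH2Cl2, 0 °C → rt; then p-TsOH·H2O (cat.), CH2Cl2, rt
Reagents that add atoms: dimethyldioxirane, CC1(C)OO1
Why: Dimethyldioxirane epoxidises the C2=C3 bond of flavones by concerted oxygen transfer, and acid then opens the epoxide at C2 (cation stabilised by O1 and the aryl group) with loss of the C3 proton to give the flavonol, so the two racemic epoxide stereocentres are erased.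

Step 13
Reactants: 19 5,7-bis(benzyloxy)-2-[5-(benzyloxy)-2,4-dimethoxyphenyl]-3-hydroxy-6,8-dimethoxy-4H-chromen-4-one
Product: 20 5,7-bis(benzyloxy)-2-[5-(benzyloxy)-2,4-dimethoxyphenyl]-3,6,8-trimethoxy-4H-chromen-4-one
Conditions: MeI, K2CO3, acetone, reflux
Reagents that add atoms: iodomethane, CI
Why: Williamson O-methylation of the 3-hydroxyl, which is the only free hydroxyl in 19.

Step 14
Reactants: 20 5,7-bis(benzyloxy)-2-[5-(benzyloxy)-2,4-dimethoxyphenyl]-3,6,8-trimethoxy-4H-chromen-4-one
Product: 21 5,7-dihydroxy-2-(5-hydroxy-2,4-dimethoxyphenyl)-3,6,8-trimethoxy-4H-chromen-4-one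
Conditions: H2 (1 atm), 10% Pd/C, EtOAc/MeOH, rt
Reagents that add atoms: none
Why: Hydrogenolysis over palladium on carbon should remove the three benzyl ethers, while the tetrasubstituted C2=C3 bond of the chromone and the methyl ethers are not reduced under one atmosphere of hydrogen.

**Compound list**

1 | 1,3,5-tris(benzyloxy)benzene | c1ccc(COc2cc(OCc3ccccc3)cc(OCc3ccccc3)c2)cc1 | starting material
2 | 1,3,5-tris(benzyloxy)-2,4-dibromobenzene | Brc1c(OCc2ccccc2)cc(OCc2ccccc2)c(Br)c1OCc1ccccc1 | intermediate
3 | 1,3,5-tris(benzyloxy)-2,4-dimethoxybenzene | COc1c(OCc2ccccc2)cc(OCc2ccccc2)c(OC)c1OCc1ccccc1 | intermediate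
4 | 2,4-dimethoxybenzene-1,3,5-triol | COc1c(O)cc(O)c(OC)c1O | intermediate
5 | 2-iodo-4,6-dimethoxybenzene-1,3,5-triol | COc1c(O)c(I)c(O)c(OC)c1O | intermediate
6 | 2-iodo-4,6-dimethoxybenzene-1,3,5-triyl triacetate | COc1c(OC(C)=O)c(I)c(OC(C)=O)c(OC)c1OC(C)=O | intermediate
7 | 2,4-dimethoxyphenol | COc1ccc(O)c(OC)c1 | starting material
8 | 1-(benzyloxy)-2,4-dimethoxybenzene | COc1ccc(OCc2ccccc2)c(OC)c1 | intermediate
9 | 1-(benzyloxy)-5-iodo-2,4-dimethoxybenzene | COc1cc(OC)c(OCc2ccccc2)cc1I | intermediate
10 | ethynyltrimethylsilane (trimethylsilylacetylene) | C#C[Si](C)(C)C | starting material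
11 | {[5-(benzyloxy)-2,4-dimethoxyphenyl]ethynyl}trimethylsilane | COc1cc(OC)c(OCc2ccccc2)cc1C#C[Si](C)(C)C | intermediate
12 | 1-(benzyloxy)-5-ethynyl-2,4-dimethoxybenzene | C#Cc1cc(OCc2ccccc2)c(OC)cc1OC | intermediate
13 | carbon monoxide | [C-]#[O+] | starting material
14 | ynone triacetate (not isolated): 2-{3-[5-(benzyloxy)-2,4-dimethoxyphenyl]prop-2-ynoyl}-4,6-dimethoxybenzene-1,3,5-triyl triacetate | COc1c(OC(C)=O)c(C(=O)C#Cc2cc(OCc3ccccc3)c(OC)cc2OC)c(OC(C)=O)c(OC)c1OC(C)=O | intermediate
15 | enaminone triol (not isolated): (E)-3-[5-(benzyloxy)-2,4-dimethoxyphenyl]-3-(diethylamino)-1-(2,4,6-trihydroxy-3,5-dimethoxyphenyl)prop-2-en-1-one | CCN(CC)/C(=C/C(=O)c1c(O)c(OC)c(O)c(OC)c1O)c1cc(OCc2ccccc2)c(OC)cc1OC | intermediate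
16 | 2-[5-(benzyloxy)-2,4-dimethoxyphenyl]-5,7-dihydroxy-6,8-dimethoxy-4H-chromen-4-one | COc1cc(OC)c(-c2cc(=O)c3c(O)c(OC)c(O)c(OC)c3o2)cc1OCc1ccccc1 | intermediate
17 | 5,7-bis(benzyloxy)-2-[5-(benzyloxy)-2,4-dimethoxyphenyl]-6,8-dimethoxy-4H-chromen-4-one | COc1cc(OC)c(-c2cc(=O)c3c(OCc4ccccc4)c(OC)c(OCc4ccccc4)c(OC)c3o2)cc1OCc1ccccc1 | intermediate
18 | flavone 2,3-epoxide (not isolated, racemic, cis-fused, one enantiomer drawn): 5,7-bis(benzyloxy)-2-[5-(benzyloxy)-2,4-dimethoxyphenyl]-2,3-epoxy-6,8-dimethoxy-2,3-dihydro-4H-chromen-4-one | O=C1c2c(OCc3ccccc3)c(OC)c(OCc3ccccc3)c(OC)c2O[C@]2(c3cc(OCc4ccccc4)c(OC)cc3OC)O[C@H]12 | intermediate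
19 | 5,7-bis(benzyloxy)-2-[5-(benzyloxy)-2,4-dimethoxyphenyl]-3-hydroxy-6,8-dimethoxy-4H-chromen-4-one | COc1cc(OC)c(-c2oc3c(OC)c(OCc4ccccc4)c(OC)c(OCc4ccccc4)c3c(=O)c2O)cc1OCc1ccccc1 | intermediate
20 | 5,7-bis(benzyloxy)-2-[5-(benzyloxy)-2,4-dimethoxyphenyl]-3,6,8-trimethoxy-4H-chromen-4-one | COc1cc(OC)c(-c2oc3c(OC)c(OCc4ccccc4)c(OC)c(OCc4ccccc4)c3c(=O)c2OC)cc1OCc1ccccc1 | intermediate
21 | 5,7-dihydroxy-2-(5-hydroxy-2,4-dimethoxyphenyl)-3,6,8-trimethoxy-4H-chromen-4-one | COc1cc(OC)c(-c2oc3c(OC)c(O)c(OC)c(O)c3c(=O)c2OC)cc1O | target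

**Step count**

Total: 14 steps. Longest linear sequence: 10 steps (steps 1–5, then 10–14); the ring B branch (steps 6–9) joins at step 10.

**Steps most likely to fail**

Step 10. The acetates may be cleaved by Et2NH before palladium has inserted. That would leave an electron-rich iodophenoxide, which inserts slowly and loses iodine by reduction. Direct alkynylation without CO uptake may also compete at the crowded position. The fallback sets out from 4 and 8 and returns at 17, so step 11 falls away. Friedel–Crafts C-acetylation of triol 4 (AcOH, BF3·OEt2, 80 °C) should give 1-(2,4,6-trihydroxy-3,5-dimethoxyphenyl)ethan-1-one F1. Benzylation with two equivalents of BnBr (K2CO3, acetone) should spare one chelated ortho hydroxyl and give 1-[2,4-bis(benzyloxy)-6-hydroxy-3,5-dimethoxyphenyl]ethan-1-one F2. Vilsmeier–Haack formylation of 8 (POCl3, DMF), directed to C5 like the iodination of step 7, should give 5-(benzyloxy)-2,4-dimethoxybenzaldehyde F3. Claisen–Schmidt condensation of F2 with F3 (KOH, EtOH) should give (E)-1-[2,4-bis(benzyloxy)-6-hydroxy-3,5-dimethoxyphenyl]-3-[5-(benzyloxy)-2,4-dimethoxyphenyl]prop-2-en-1-one F4. Oxidative cyclisation of the 2'-hydroxychalcone (I2 cat., DMSO, 120 °C) should then close ring C to 17.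

Step 2. The second substitution, at a bromide flanked by two benzyloxy groups, may stall, and reductive loss of bromine may take over. The fallback sets out from 2 and returns at 3. Palladium-catalysed hydroxylation of both C–Br bonds (Pd2(dba)3, tBuXPhos, KOH, dioxane/H2O, 100 °C) should give 2,4,6-tris(benzyloxy)benzene-1,3-diol F5. Double O-methylation (MeI, K2CO3, acetone) should then give 3, so the methyl groups arrive by Williamson alkylation instead of by substitution at the arene.

Step 12. Dimethyldioxirane may oxidise the electron-rich ring B or the benzylic C–H bonds of the benzyl ethers faster than it epoxidises the electron-poor enone. The fallback sets out from 17 and returns at 19. Deprotonation at C3 with LDA (THF, −78 °C) should give {5,7-bis(benzyloxy)-2-[5-(benzyloxy)-2,4-dimethoxyphenyl]-6,8-dimethoxy-4-oxo-4H-chromen-3-yl}lithium F6. Trapping with B(OMe)3 should give dimethyl {5,7-bis(benzyloxy)-2-[5-(benzyloxy)-2,4-dimethoxyphenyl]-6,8-dimethoxy-4-oxo-4H-chromen-3-yl}boronate F7. Oxidation of the C–B bond with H2O2/AcOH at 0 °C should then give 19.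

**Further compounds**

F1 | step 10 | 1-(2,4,6-trihydroxy-3,5-dimethoxyphenyl)ethan-1-one | CC(=O)c1c(O)c(OC)c(O)c(OC)c1O
F2 | step 10 | 1-[2,4-bis(benzyloxy)-6-hydroxy-3,5-dimethoxyphenyl]ethan-1-one | CC(=O)c1c(O)c(OC)c(OCc2ccccc2)c(OC)c1OCc1ccccc1
F3 | step 10 | 5-(benzyloxy)-2,4-dimethoxybenzaldehyde | COc1cc(OC)c(OCc2ccccc2)cc1C=O
F4 | step 10 | (E)-1-[2,4-bis(benzyloxy)-6-hydroxy-3,5-dimethoxyphenyl]-3-[5-(benzyloxy)-2,4-dimethoxyphenyl]prop-2-en-1-one | COc1cc(OC)c(OCc2ccccc2)cc1/C=C/C(=O)c1c(O)c(OC)c(OCc2ccccc2)c(OC)c1OCc1ccccc1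
F5 | step 2 | 2,4,6-tris(benzyloxy)benzene-1,3-diol | Oc1c(OCc2ccccc2)cc(OCc2ccccc2)c(O)c1OCc1ccccc1
F6 | step 12 | {5,7-bis(benzyloxy)-2-[5-(benzyloxy)-2,4-dimethoxyphenyl]-6,8-dimethoxy-4-oxo-4H-chromen-3-yl}lithium | [Li]c1c(-c2cc(OCc3ccccc3)c(OC)cc2OC)oc2c(OC)c(OCc3ccccc3)c(OC)c(OCc3ccccc3)c2c1=O
F7 | step 12 | dimethyl {5,7-bis(benzyloxy)-2-[5-(benzyloxy)-2,4-dimethoxyphenyl]-6,8-dimethoxy-4-oxo-4H-chromen-3-yl}boronate | COB(OC)c1c(-c2cc(OCc3ccccc3)c(OC)cc2OC)oc2c(OC)c(OCc3ccccc3)c(OC)c(OCc3ccccc3)c2c1=O
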